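The benzene ring of the chroman (C4a, C5–C8, C8a) is made last. Its ester sits at C6, para to the O1-bearing C8a, which is the pattern methyl coumalate imprints on a ketene acetal. The precursor is therefore the cyclic silyl ketene acetal of a δ-lactone that already holds O1, C2 (methyl, allyl) and C3 (silyloxy) with both stereocentres set; its two sp2 carbons become C8a and C4a. One thermal operation forms C4a–C5 and C8–C8a, expels CO2 and silanol, and delivers the complete chroman benzoate. The stereodiad comes from one desymmetrising reduction of an achiral dione followed by Baeyer–Villiger oxygen insertion.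

Key step: step 6

Remarks on the chemistry:
- Chroman numbering (O1, C2, C3, C4, C4a, C5–C8, C8a) is used for all bicyclic compounds. The target is (2R,3R), with the acetoxy group cis to the C2 side chain.
- This requires ketol 4 in the (2R,3R) series with hydroxyl cis to allyl. Baker's yeast reduction of dione 3 leads to the (2S,3S) series, which would end in the enantiomer of the target, so a chemical catalyst whose antipode can be chosen is used.
- Assumption: RuCl(p-cymene)[(R,R)-TsDPEN] is taken to deliver the 3R carbinol. If the sense of induction proves opposite, the (S,S) antipode is used and nothing else changes.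
- Precursor design: the ketene acetal carries the bulky tert-butyldimethylsilyl group, which allows isolation without aqueous work-up, transfers silicon slowly and leaves as a good silanolate nucleofuge. The C3 oxygen carries the same group, so one reagent serves both silylations and no acyl group is exposed to the amide base.

Step 1
Reactants: 1 2-methylcyclopentane-1,3-dione; 2 allyl bromide
Product: 3 2-allyl-2-methylcyclopentane-1,3-dione
Conditions: 1 M NaOH (aq), 2 (2 equiv), rt
Reagents that add atoms: none
Why: C-alkylation of the stabilised 1,3-dione enolate by SN2 reaction with the allylic bromide is the standard way to quaternise C2 of a 2-alkylcyclopentane-1,3-dione; no stereocentre arises because the product keeps a mirror plane.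

Step 2
Reactants: 3 2-allyl-2-methylcyclopentane-1,3-dione
Product: 4 (2R,3R)-2-allyl-3-hydroxy-2-methylcyclopentan-1-one
Conditions: RuCl(p-cymene)[(R,R)-TsDPEN] (1 mol %), HCO2H/Et3N (5:2), CH2Cl2, 25 °C, stopped at consumption of 3
Reagents that add atoms: none
Why: Noyori asymmetric transfer hydrogenation desymmetrises the prochiral dione, since the chiral Ru hydride selects one of the two enantiotopic carbonyls and delivers hydride to the face opposite the larger allyl group, so the carbinol (3R) and the quaternary centre (2R) are fixed in the same event with hydroxyl cis to allyl.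

Step 3
Reactants: 4 (2R,3R)-2-allyl-3-hydroxy-2-methylcyclopentan-1-one
Product: 5 (2R,3R)-2-allyl-3-(tert-butyldimethylsilyloxy)-2-methylcyclopentan-1-one
Conditions: t-BuMe2SiCl, imidazole, DMF, rt to 40 °C
Reagents that add atoms: tert-butyldimethylsilyl chloride, CC(C)(C)[Si](C)(C)Cl
Why: Imidazole-promoted silylation of a secondary alcohol gives a silyl ether that withstands peracid, amide base and heat, and no stereocentre is touched.

Step 4
Reactants: 5 (2R,3R)-2-allyl-3-(tert-butyldimethylsilyloxy)-2-methylcyclopentan-1-one
Product: 6 (5R,6R)-6-allyl-5-(tert-butyldimethylsilyloxy)-6-methyltetrahydro-2H-pyran-2-one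
Conditions: mCPBA (1.5 equiv), NaHCO3, CH2Cl2, 0 °C → rt
Reagents that add atoms: mCPBA (3-chloroperoxybenzoic acid), O=C(OO)c1cccc(Cl)c1
Why: Baeyer–Villiger oxidation, in which the quaternary carbon of the Criegee adduct migrates in preference to the methylene and with retention, so the ring oxygen lands on the quaternary centre, while the monosubstituted alkene is the least reactive alkene class toward peracid and the buffer protects the silyl ether.

Step 5
Reactants: 6 (5R,6R)-6-allyl-5-(tert-butyldimethylsilyloxy)-6-methyltetrahydro-2H-pyran-2-one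
Product: 8 tert-butyl{[(2R,3R)-2-allyl-6-(tert-butyldimethylsilyloxy)-2-methyl-3,4-dihydro-2H-pyran-3-yl]oxy}dimethylsilane, via lithium lactone enolate 7 (not isolated)
Conditions: LiN(i-Pr)2, THF, −78 °C; then t-BuMe2SiCl, DMPU, −78 °C → rt; pentane, filtration, no aqueous work-up
Reagents that add atoms: tert-butyldimethylsilyl chloride, CC(C)(C)[Si](C)(C)Cl
Why: Kinetic deprotonation of the lactone at its only α-methylene and O-silylation of the lithium enolate in the presence of DMPU is the standard preparation of cyclic silyl ketene acetals, and both stereocentres are remote from the enolate and unaffected.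

Step 6
Reactants: 8 tert-butyl{[(2R,3R)-2-allyl-6-(tert-butyldimethylsilyloxy)-2-methyl-3,4-dihydro-2H-pyran-3-yl]oxy}dimethylsilane; 9 methyl coumalate
Product: 12 methyl (2R,3R)-2-allyl-3-(tert-butyldimethylsilyloxy)-2-methylchroman-6-carboxylate, via bridged lactone cycloadduct 10 (not isolated), via dihydrochroman silyl ketal 11 (not isolated)
Conditions: 8 (1.3 equiv), PhMe, 60 → 110 °C, sealed tube, Ar
Reagents that add atoms: none
Why: Inverse-electron-demand Diels–Alder reaction, in which the nucleophilic CH terminus of 8 (future C4a) bonds to C6 of the pyrone (the electrophilic position β to the ester and δ to the lactone carbonyl) and the acetal carbon (future C8a) bonds to C3, giving the 2-oxabicyclo[2.2.2]oct-5-en-3-one 10. Retro-[4+2] loss of CO2 gives diene 11, which aromatises by loss of tert-butyldimethylsilanol across C4a–C8a. The closest known reaction type is the conversion of methyl coumalate with ketene acetals or enol ethers into benzoates. The benzene ring closes by intermolecular [4+2] cycloaddition that forms C4a–C5 and C8–C8a on the intact dihydropyran, so the oxygen ring is carried through and not closed here. No stereocentre is created in the product, since the four transient sp3 centres of 10 are erased and C2 and C3 lie outside the reacting π system. The step needs regioselectivity, secured by the matched polarity of the two partners (ester at C6, para to O1), and expulsion of silanol in place of the ring oxygen, secured because suprafacial addition puts H-4a cis to the silyloxy group, silanolate is the better nucleofuge and leaves an alkoxy-stabilised cyclohexadienyl cation, and any opening of the tethered ring alkoxide can reverse before aromatisation.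

Step 7
Reactants: 12 methyl (2R,3R)-2-allyl-3-(tert-butyldimethylsilyloxy)-2-methylchroman-6-carboxylate
Product: 13 methyl (2R,3R)-2-allyl-3-hydroxy-2-methylchroman-6-carboxylate
Conditions: Bu4NF, THF, 0 °C → rt
Reagents that add atoms: none
Why: Fluoride-driven desilylation, powered by the strong Si–F bond, frees the C3 alcohol without touching the methyl ester, the alkene or the tertiary alkyl aryl ether, and C3 keeps its configuration because its C–O bond is not broken.

Step 8
Reactants: 13 methyl (2R,3R)-2-allyl-3-hydroxy-2-methylchroman-6-carboxylate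
Product: 14 methyl (2R,3R)-3-acetoxy-2-allyl-2-methylchroman-6-carboxylate
Conditions: Ac2O, pyridine, DMAP (cat.), CH2Cl2, rt
Reagents that add atoms: acetic anhydride, CC(=O)OC(C)=O
Why: DMAP-catalysed acylation esterifies the hindered secondary alcohol, which is the only free hydroxyl in the molecule, with retention at C3.

Step 9
Reactants: 14 methyl (2R,3R)-3-acetoxy-2-allyl-2-methylchroman-6-carboxylate; 15 2-methylbut-3-en-2-ol
Product: 16 methyl (2R,3R)-3-acetoxy-2-[(2E)-4-hydroxy-4-methylpent-2-en-1-yl]-2-methylchroman-6-carboxylate
Conditions: second-generation Grubbs catalyst RuCl2(=CHPh)(PCy3)(H2IMes) (5 mol %), 15 (5–10 equiv), CH2Cl2, 40 °C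
Reagents that add atoms: none
Why: Olefin cross-metathesis between the unhindered terminal alkene and the tertiary allylic alcohol, which hardly homodimerises and is used in excess, should give the E-alkene under thermodynamic control with loss of ethylene, and ester, acetate and free hydroxyl are tolerated by the Ru carbene.

Compound list
1 | 2-methylcyclopentane-1,3-dione | CC1C(=O)CCC1=O | starting material
2 | allyl bromide | C=CCBr | starting material
3 | 2-allyl-2-methylcyclopentane-1,3-dione | C=CCC1(C)C(=O)CCC1=O | intermediate
4 | (2R,3R)-2-allyl-3-hydroxy-2-methylcyclopentan-1-one (hydroxyl cis to allyl) | O=C1CC[C@@H](O)[C@@]1(C)CC=C | intermediate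
5 | (2R,3R)-2-allyl-3-(tert-butyldimethylsilyloxy)-2-methylcyclopentan-1-one | O=C1CC[C@@H](O[Si](C)(C)C(C)(C)C)[C@@]1(C)CC=C | intermediate
6 | (5R,6R)-6-allyl-5-(tert-butyldimethylsilyloxy)-6-methyltetrahydro-2H-pyran-2-one | O=C1CC[C@@H](O[Si](C)(C)C(C)(C)C)[C@@](C)(CC=C)O1 | intermediate
7 | lithium enolate of lactone 6 (not isolated) | [Li+].[O-]C1=CC[C@@H](O[Si](C)(C)C(C)(C)C)[C@@](C)(CC=C)O1 | intermediate
8 | tert-butyl{[(2R,3R)-2-allyl-6-(tert-butyldimethylsilyloxy)-2-methyl-3,4-dihydro-2H-pyran-3-yl]oxy}dimethylsilane (cyclic silyl ketene acetal) | CC(C)(C)[Si](C)(C)OC1=CC[C@@H](O[Si](C)(C)C(C)(C)C)[C@@](C)(CC=C)O1 | intermediate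
9 | methyl coumalate (methyl 2-oxo-2H-pyran-5-carboxylate) | COC(=O)C1=COC(=O)C=C1 | starting material
10 | bridged lactone cycloadduct: 2-oxabicyclo[2.2.2]oct-5-en-3-one fused across C4a–C8a to the pyran ring, ester on the alkene, silyloxy groups at C3 and C8a; new centres C4a, C5, C8, C8a as a mixture (not isolated) | COC(=O)C1=CC2C(=O)OC1C3C[C@@H](O[Si](C)(C)C(C)(C)C)[C@@](C)(CC=C)OC23O[Si](C)(C)C(C)(C)C | intermediate
11 | dihydrochroman silyl ketal: methyl (2R,3R)-2-allyl-3,8a-bis(tert-butyldimethylsilyloxy)-2-methyl-3,4,4a,8a-tetrahydro-2H-chromene-6-carboxylate, H-4a cis to the C8a silyloxy group (not isolated) | COC(=O)C1=CC2C[C@@H](O[Si](C)(C)C(C)(C)C)[C@@](C)(CC=C)OC2(O[Si](C)(C)C(C)(C)C)C=C1 | intermediate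
12 | methyl (2R,3R)-2-allyl-3-(tert-butyldimethylsilyloxy)-2-methylchroman-6-carboxylate | COC(=O)c1ccc2c(c1)C[C@@H](O[Si](C)(C)C(C)(C)C)[C@@](C)(CC=C)O2 | intermediate
13 | methyl (2R,3R)-2-allyl-3-hydroxy-2-methylchroman-6-carboxylate | COC(=O)c1ccc2c(c1)C[C@@H](O)[C@@](C)(CC=C)O2 | intermediate
14 | methyl (2R,3R)-3-acetoxy-2-allyl-2-methylchroman-6-carboxylate | COC(=O)c1ccc2c(c1)C[C@@H](OC(C)=O)[C@@](C)(CC=C)O2 | intermediate
15 | 2-methylbut-3-en-2-ol | C=CC(C)(C)O | starting material
16 | methyl (2R,3R)-3-acetoxy-2-[(2E)-4-hydroxy-4-methylpent-2-en-1-yl]-2-methylchroman-6-carboxylate (CNP0075640.1) | COC(=O)c1ccc2c(c1)C[C@@H](OC(C)=O)[C@@](C)(C/C=C/C(C)(C)O)O2 | target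

Total step count: 9. Longest linear sequence: 9 steps, from 2-methylcyclopentane-1,3-dione to the target.

Steps most likely to fail

Step 6. The cyclohexadiene may aromatise by expelling the ring oxygen, which opens the pyran, in place of silanol. The ketene acetal may also add in conjugate fashion with silyl transfer and never close the second bond, or hydrolyse before it reacts. The fallback builds the same benzene ring by a normal-demand Diels–Alder reaction in which the pyran oxygen has no competing leaving group. It sets out from lactone 6. KN(SiMe3)2 and (PhO)2P(O)Cl (THF, DMPU, −78 °C) should give the ketene acetal phosphate, diphenyl (2R,3R)-2-allyl-3-(tert-butyldimethylsilyloxy)-2-methyl-3,4-dihydro-2H-pyran-6-yl phosphate F1. Stille coupling with CH2=CHSnBu3 (Pd(PPh3)4, LiCl, THF, reflux) should give the 2-alkoxy-1,3-diene, tert-butyl{[(2R,3R)-2-allyl-2-methyl-6-vinyl-3,4-dihydro-2H-pyran-3-yl]oxy}dimethylsilane F2. Diels–Alder reaction with methyl propiolate (PhMe, 80–110 °C) should give, with the usual para orientation of a 2-alkoxydiene, the cyclohexa-1,4-diene methyl (2R,3R)-2-allyl-3-(tert-butyldimethylsilyloxy)-2-methyl-3,4,4a,7-tetrahydro-2H-chromene-6-carboxylate F3. Dehydrogenation with DDQ (PhMe, rt) comes back to the route at chroman 12.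

Step 4. The peracid may epoxidise the terminal alkene while oxygen insertion at the hindered cyclopentanone is slow. The fallback masks the alkene during the oxidation. It sets out from ketone 5. Br2 (CH2Cl2, −78 °C) should give (2R,3R)-3-(tert-butyldimethylsilyloxy)-2-(2,3-dibromopropyl)-2-methylcyclopentan-1-one F4, as epimers at the new CHBr centre, which is of no consequence. mCPBA/NaHCO3 (CH2Cl2, rt) then performs the same oxygen insertion to (5R,6R)-5-(tert-butyldimethylsilyloxy)-6-(2,3-dibromopropyl)-6-methyltetrahydro-2H-pyran-2-one F5. Zn dust (AcOH, THF, 0 °C → rt) regenerates the alkene and comes back to the route at lactone 6.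

Step 2. The catalyst may reduce the other enantiotopic carbonyl, discriminate poorly between the faces syn and anti to the allyl group, or carry the ketol on to the diol. The fallback replaces desymmetrisation by resolution. It sets out from dione 3. NaBH4 (0.3 equiv, MeOH, −60 °C) should give the racemic cis ketol, that is 4 together with its mirror image (2S,3S)-2-allyl-3-hydroxy-2-methylcyclopentan-1-one F6. Lipase-catalysed acylation (Candida antarctica lipase B, vinyl acetate, t-BuOMe, 30 °C) is expected, by the empirical size rule for secondary alcohols, to acetylate the 3R enantiomer to (1R,2R)-2-allyl-2-methyl-3-oxocyclopentyl acetate F7. This is separated from unreacted F6 and methanolysed (K2CO3, MeOH, 0 °C) to come back to the route at ketol 4.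

Further compounds
F1 | step 6 | diphenyl (2R,3R)-2-allyl-3-(tert-butyldimethylsilyloxy)-2-methyl-3,4-dihydro-2H-pyran-6-yl phosphate | O=P(Oc1ccccc1)(Oc1ccccc1)OC1=CC[C@@H](O[Si](C)(C)C(C)(C)C)[C@@](C)(CC=C)O1
F2 | step 6 | tert-butyl{[(2R,3R)-2-allyl-2-methyl-6-vinyl-3,4-dihydro-2H-pyran-3-yl]oxy}dimethylsilane | C=CC1=CC[C@@H](O[Si](C)(C)C(C)(C)C)[C@@](C)(CC=C)O1
F3 | step 6 | methyl (2R,3R)-2-allyl-3-(tert-butyldimethylsilyloxy)-2-methyl-3,4,4a,7-tetrahydro-2H-chromene-6-carboxylate (epimers at C4a) | COC(=O)C1=CC2C[C@@H](O[Si](C)(C)C(C)(C)C)[C@@](C)(CC=C)OC2=CC1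
F4 | step 4 | (2R,3R)-3-(tert-butyldimethylsilyloxy)-2-(2,3-dibromopropyl)-2-methylcyclopentan-1-one (epimers at CHBr) | O=C1CC[C@@H](O[Si](C)(C)C(C)(C)C)[C@@]1(C)CC(Br)CBr
F5 | step 4 | (5R,6R)-5-(tert-butyldimethylsilyloxy)-6-(2,3-dibromopropyl)-6-methyltetrahydro-2H-pyran-2-one (epimers at CHBr) | O=C1CC[C@@H](O[Si](C)(C)C(C)(C)C)[C@@](C)(CC(Br)CBr)O1
F6 | step 2 | (2S,3S)-2-allyl-3-hydroxy-2-methylcyclopentan-1-one | O=C1CC[C@H](O)[C@]1(C)CC=C
F7 | step 2 | (1R,2R)-2-allyl-2-methyl-3-oxocyclopentyl acetate | O=C1CC[C@@H](OC(C)=O)[C@@]1(C)CC=C
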